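**Retrosynthetic overview**
1. Target 20 ⇐ 19 by cleaving one 4-methoxybenzyl ether (the 4-OH of unit B).
2. Unit A of 19 (arene, then δ-lactone) ⇐ linear pentaketide 17 by C2→C7 aldol aromatisation and lactonisation; 17 ⇐ trianion of triketide 3 + aryloxy ester 16, so the benzylic ether stereocentre exists before ring A does.
3. 16 ⇐ phenol 14 (unit B) + cyclic sulfate 7 (SN2 at the α-carbon, inversion).
4. 14 ⇐ 3 + erythro ester 11 by the same aldol aromatisation/lactonisation; 11 ⇐ 7 (acetate inversion, then α-O-protection); 7 ⇐ threonine-derived acetonide 4; 3 ⇐ 1 + 2.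
5. Ring order: arene B → lactone B → arene A → lactone A.

Unit A is the isochromanone whose C4 carries the aryl ether; unit B is the one with the free 4-OH. Both are (3R,4S), i.e. trans.

Assumption: anions (enolates, alkoxides, phenoxides) and tetrahedral adducts of numbered compounds are treated as states of those compounds and carry no separate numbers.

**Route**

Step 1
Reactants: 1 methyl 4-methoxy-3-oxobutanoate; 2 N-methoxy-N-methylacetamide
Product: 3 methyl 4-methoxy-3,5-dioxohexanoate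
Conditions: LiN(iPr)2 (2.1 equiv), THF, −78 → 0 °C; then 2, −78 → 0 °C; aq. HCl
Reagents that add atoms: none
Why: Weiler dianion γ-acylation (Claisen type) with a Weinreb amide, whose chelated tetrahedral adduct prevents over-addition and proton quench; no stereocentre is set because C4 stays enolisable.

Step 2
Reactants: 4 methyl (4S,5R)-2,2,5-trimethyl-1,3-dioxolane-4-carboxylate
Product: 5 methyl (2S,3R)-2,3-dihydroxybutanoate
Conditions: HCl (cat.), MeOH, 25 °C
Reagents that add atoms: none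
Why: Acid-catalysed transketalisation (acetonide methanolysis) frees the threo diol without touching either stereocentre.

Step 3
Reactants: 5 methyl (2S,3R)-2,3-dihydroxybutanoate
Product: 7 methyl (4S,5R)-5-methyl-1,3,2-dioxathiolane-4-carboxylate 2,2-dioxide, via cyclic sulfite 6 (not isolated)
Conditions: SOCl2, CH2Cl2, 0 → 40 °C; then RuCl3·3H2O (cat.), NaIO4, MeCN–H2O, 0 °C
Reagents that add atoms: thionyl chloride, O=S(Cl)Cl; sodium periodate NaIO4, [Na+].[O-]I(=O)(=O)=O
Why: Sharpless cyclic sulfate synthesis (cyclic sulfite formation, then RuO4-catalysed oxidation at sulfur), with retention at both carbons.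

Step 4
Reactants: 7 methyl (4S,5R)-5-methyl-1,3,2-dioxathiolane-4-carboxylate 2,2-dioxide
Product: 9 methyl (2R,3R)-2,3-dihydroxybutanoate, via acetoxy sulfate cesium salt 8 (not isolated)
Conditions: CsOAc, DMF, 25 °C; then H2SO4 (cat.), MeOH, 50 °C
Reagents that add atoms: cesium acetate, CC(=O)[O-].[Cs+]
Why: Cyclic sulfates of α,β-dihydroxy esters are opened by carboxylates at the ester-activated α-carbon (SN2, inversion at C2, giving the erythro 2R,3R series), and acidic methanolysis then cleaves the sulfate monoester at sulfur and the acetate at the acyl carbon, both with retention.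

Step 5
Reactants: 9 methyl (2R,3R)-2,3-dihydroxybutanoate
Product: 11 methyl (2R,3R)-3-hydroxy-2-[(4-methoxybenzyl)oxy]butanoate, via stannylene acetal 10 (not isolated)
Conditions: Bu2SnO, PhMe, reflux (−H2O); then 4-MeOC6H4CH2Cl, Bu4NI (cat.), PhMe, 80 °C
Reagents that add atoms: 4-methoxybenzyl chloride, COc1ccc(CCl)cc1
Why: Stannylene acetal-mediated regioselective mono-O-alkylation at the more acidic α-oxygen next to the ester; no stereocentre is touched.

Step 6
Reactants: 3 methyl 4-methoxy-3,5-dioxohexanoate; 11 methyl (2R,3R)-3-hydroxy-2-[(4-methoxybenzyl)oxy]butanoate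
Product: 14 (3R,4S)-6,8-dihydroxy-7-methoxy-4-[(4-methoxybenzyl)oxy]-3-methylisochroman-1-one, via linear triketo ester 12 (not isolated), via resorcylate methyl ester 13 (not isolated)
Conditions: 3 (2.5 equiv), LiN(iPr)2 (8.5 equiv), THF, 0 °C; then 11, −78 → 0 °C; AcOH; NaHCO3/Na2CO3 buffer (pH 9.5), MeOH–H2O, 25 °C; pyridinium p-toluenesulfonate (cat.), PhMe, 80 °C
Reagents that add atoms: none
Why: Harris-type biomimetic polyketide condensation in which the terminal carbanion of the trianion of 3 is acylated by the ester of 11 (Claisen), the 3,5,7-triketo ester 12 undergoes C2→C7 intramolecular aldol condensation and enolisation to resorcylate 13, and mild acid closes the δ-lactone through the only free hydroxyl (O4 is blocked, so no phthalide can form), carrying both stereocentres of 11 unchanged into (3R,4S).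

Step 7
Reactants: 14 (3R,4S)-6,8-dihydroxy-7-methoxy-4-[(4-methoxybenzyl)oxy]-3-methylisochroman-1-one; 7 methyl (4S,5R)-5-methyl-1,3,2-dioxathiolane-4-carboxylate 2,2-dioxide
Product: 16 methyl (2R,3R)-3-hydroxy-2-({(3R,4S)-8-hydroxy-7-methoxy-4-[(4-methoxybenzyl)oxy]-3-methyl-1-oxoisochroman-6-yl}oxy)butanoate, via sulfate monoester cesium salt 15 (not isolated)
Conditions: Cs2CO3 (1.0 equiv), DMF, 0 → 25 °C; then H2SO4 (cat.), H2O (2 equiv), THF, 25 °C
Reagents that add atoms: none
Why: Cyclic sulfate opening in which the cesium 6-phenoxide of 14 (the 8-OH stays hydrogen-bonded to the lactone carbonyl) attacks the α-carbon of 7 by SN2, inverting C2 to R, after which the β-sulfate monoester is hydrolysed at sulfur with retention, fixing the ether stereocentre of unit A as (2R,3R).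

Step 8
Reactants: 3 methyl 4-methoxy-3,5-dioxohexanoate; 16 methyl (2R,3R)-3-hydroxy-2-({(3R,4S)-8-hydroxy-7-methoxy-4-[(4-methoxybenzyl)oxy]-3-methyl-1-oxoisochroman-6-yl}oxy)butanoate
Product: 19 (3R,4S)-6,8-dihydroxy-4-({(3R,4S)-8-hydroxy-7-methoxy-4-[(4-methoxybenzyl)oxy]-3-methyl-1-oxoisochroman-6-yl}oxy)-7-methoxy-3-methylisochroman-1-one, via linear triketo ester 17 (not isolated), via resorcylate methyl ester 18 (not isolated)
Conditions: 3 (3 equiv), LiN(iPr)2 (11 equiv), THF, 0 °C; then 16, −78 → −20 °C; AcOH; NaHCO3/Na2CO3 buffer (pH 9.5), MeOH–H2O, 25 °C; pyridinium p-toluenesulfonate (cat.), PhMe, 80 °C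
Reagents that add atoms: none
Why: Proposed new method: the Claisen acylation, C2→C7 aldol aromatisation and δ-lactonisation sequence of step 6 is run on the unprotected aryloxy ester 16, where the α-alkoxy-activated aliphatic methyl ester should be far more electrophilic than the unit B lactone (deactivated by its ortho phenoxide), the hydroxyls ride as lithium alkoxides, and C8 should stay configurationally stable because the new C7 ketone is enolised towards C6 and then becomes an sp2 ring carbon, so ring A forms around the preset (2R,3R) centres to give the (3R,4S) lactone; the closest known reaction type is acylation of the trianion of methyl 3,5-dioxohexanoate with esters followed by aldol cyclisation of the triketo ester to a resorcylate (Harris polyketide synthesis).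

Step 9
Reactants: 19 (3R,4S)-6,8-dihydroxy-4-({(3R,4S)-8-hydroxy-7-methoxy-4-[(4-methoxybenzyl)oxy]-3-methyl-1-oxoisochroman-6-yl}oxy)-7-methoxy-3-methylisochroman-1-one
Product: 20 (3R,4S)-6,8-dihydroxy-4-{[(3R,4S)-4,8-dihydroxy-7-methoxy-3-methyl-1-oxoisochroman-6-yl]oxy}-7-methoxy-3-methylisochroman-1-one
Conditions: CF3CO2H/CH2Cl2 (1:9), anisole (5 equiv), 0 °C
Reagents that add atoms: none
Why: Acidolytic cleavage of the 4-methoxybenzyl ether (cation trapped by anisole in a Friedel–Crafts alkylation) frees the 4-OH of unit B with retention, and the preformed six-membered lactone cannot translactonise under anhydrous acid.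

**Compound list**
1 | methyl 4-methoxy-3-oxobutanoate | COCC(=O)CC(=O)OC | starting material
2 | N-methoxy-N-methylacetamide | CC(=O)N(C)OC | starting material
3 | methyl 4-methoxy-3,5-dioxohexanoate | COC(=O)CC(=O)C(OC)C(C)=O | intermediate
4 | methyl (4S,5R)-2,2,5-trimethyl-1,3-dioxolane-4-carboxylate | C[C@H]1OC(C)(C)O[C@@H]1C(=O)OC | starting material
5 | methyl (2S,3R)-2,3-dihydroxybutanoate | C[C@@H](O)[C@H](O)C(=O)OC | intermediate
6 | methyl (4S,5R)-5-methyl-1,3,2-dioxathiolane-4-carboxylate 2-oxide (both sulfur epimers) | C[C@H]1OS(=O)O[C@@H]1C(=O)OC | intermediate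
7 | methyl (4S,5R)-5-methyl-1,3,2-dioxathiolane-4-carboxylate 2,2-dioxide | C[C@H]1OS(=O)(=O)O[C@@H]1C(=O)OC | intermediate
8 | cesium (2R,3R)-3-(acetyloxy)-4-methoxy-4-oxobutan-2-yl sulfate | C[C@@H](OS(=O)(=O)[O-])[C@@H](OC(C)=O)C(=O)OC.[Cs+] | intermediate
9 | methyl (2R,3R)-2,3-dihydroxybutanoate | C[C@@H](O)[C@@H](O)C(=O)OC | intermediate
10 | methyl (4R,5R)-2,2-dibutyl-5-methyl-1,3,2-dioxastannolane-4-carboxylate | C[C@H]1O[Sn](CCCC)(CCCC)O[C@H]1C(=O)OC | intermediate
11 | methyl (2R,3R)-3-hydroxy-2-[(4-methoxybenzyl)oxy]butanoate | C[C@@H](O)[C@@H](OCc1ccc(OC)cc1)C(=O)OC | intermediate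
12 | methyl (8R,9R)-9-hydroxy-4-methoxy-8-[(4-methoxybenzyl)oxy]-3,5,7-trioxodecanoate | C[C@@H](O)[C@@H](OCc1ccc(OC)cc1)C(=O)CC(=O)C(OC)C(=O)CC(=O)OC | intermediate
13 | methyl 2,4-dihydroxy-6-{(1S,2R)-2-hydroxy-1-[(4-methoxybenzyl)oxy]propyl}-3-methoxybenzoate | C[C@@H](O)[C@@H](OCc1ccc(OC)cc1)c1cc(O)c(OC)c(O)c1C(=O)OC | intermediate
14 | (3R,4S)-6,8-dihydroxy-7-methoxy-4-[(4-methoxybenzyl)oxy]-3-methylisochroman-1-one | COc1c(O)cc2c(c1O)C(=O)O[C@H](C)[C@H]2OCc1ccc(OC)cc1 | intermediate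
15 | cesium (2R,3R)-3-({(3R,4S)-8-hydroxy-7-methoxy-4-[(4-methoxybenzyl)oxy]-3-methyl-1-oxoisochroman-6-yl}oxy)-4-methoxy-4-oxobutan-2-yl sulfate | C[C@@H](OS(=O)(=O)[O-])[C@@H](Oc1cc2c(c(O)c1OC)C(=O)O[C@H](C)[C@H]2OCc1ccc(OC)cc1)C(=O)OC.[Cs+] | intermediate
16 | methyl (2R,3R)-3-hydroxy-2-({(3R,4S)-8-hydroxy-7-methoxy-4-[(4-methoxybenzyl)oxy]-3-methyl-1-oxoisochroman-6-yl}oxy)butanoate | C[C@@H](O)[C@@H](Oc1cc2c(c(O)c1OC)C(=O)O[C@H](C)[C@H]2OCc1ccc(OC)cc1)C(=O)OC | intermediate
17 | methyl (8R,9R)-9-hydroxy-8-({(3R,4S)-8-hydroxy-7-methoxy-4-[(4-methoxybenzyl)oxy]-3-methyl-1-oxoisochroman-6-yl}oxy)-4-methoxy-3,5,7-trioxodecanoate | C[C@@H](O)[C@@H](Oc1cc2c(c(O)c1OC)C(=O)O[C@H](C)[C@H]2OCc1ccc(OC)cc1)C(=O)CC(=O)C(OC)C(=O)CC(=O)OC | intermediate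
18 | methyl 2,4-dihydroxy-6-[(1S,2R)-2-hydroxy-1-({(3R,4S)-8-hydroxy-7-methoxy-4-[(4-methoxybenzyl)oxy]-3-methyl-1-oxoisochroman-6-yl}oxy)propyl]-3-methoxybenzoate | C[C@@H](O)[C@@H](Oc1cc2c(c(O)c1OC)C(=O)O[C@H](C)[C@H]2OCc1ccc(OC)cc1)c1cc(O)c(OC)c(O)c1C(=O)OC | intermediate
19 | (3R,4S)-6,8-dihydroxy-4-({(3R,4S)-8-hydroxy-7-methoxy-4-[(4-methoxybenzyl)oxy]-3-methyl-1-oxoisochroman-6-yl}oxy)-7-methoxy-3-methylisochroman-1-one | COc1c(O)cc2c(c1O)C(=O)O[C@H](C)[C@H]2Oc1cc2c(c(O)c1OC)C(=O)O[C@H](C)[C@H]2OCc1ccc(OC)cc1 | intermediate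
20 | (3R,4S)-6,8-dihydroxy-4-{[(3R,4S)-4,8-dihydroxy-7-methoxy-3-methyl-1-oxoisochroman-6-yl]oxy}-7-methoxy-3-methylisochroman-1-one | COc1c(O)cc2c(c1O)C(=O)O[C@H](C)[C@H]2Oc1cc2c(c(O)c1OC)C(=O)O[C@H](C)[C@H]2O | target

**Step count**
Total: 9 steps. Longest linear sequence: 8 steps (4 → 5 → 7 → 9 → 11 → 14 → 16 → 19 → 20). Compound 3 is made in one step on a side branch and used twice; 7 is also used twice.

**Three steps most likely to fail**

Step 8. The trianion may deprotonate 16 at C2 instead of acylating it (loss of the ether stereocentre), may attack the lactone of unit B, or may react sluggishly with a polyanionic substrate. The fallback sets out from 16 and comes back to the route at 17. Compound 16 is condensed in a crossed Claisen reaction with an excess of the lithium enolate of 2 (LiN(iPr)2, THF, −78 °C) to give the β-keto Weinreb amide (4R,5R)-5-hydroxy-4-({(3R,4S)-8-hydroxy-7-methoxy-4-[(4-methoxybenzyl)oxy]-3-methyl-1-oxoisochroman-6-yl}oxy)-N-methoxy-N-methyl-3-oxohexanamide F1. The dianion of 1 (LiN(iPr)2, 2 equiv per 1, used in excess) then adds through its methoxy-bearing γ-carbon to the amide carbonyl of F1, which is held as its enolate. Acidic work-up gives 17, which is aromatised and lactonised as in step 8. The chain is thus assembled in two Claisen stages from two small, cheap nucleophiles instead of one trianion.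

Step 6. The free δ-hydroxyl of 12 may add to the C5 ketone and dehydrate to a dihydropyranone, or 12 may undergo retro-aldol cleavage, before the C2→C7 aldol takes place. The fallback sets out from 11 and comes back to the route at 13. Compound 11 is silylated (Et3SiCl, imidazole, CH2Cl2) to methyl (2R,3R)-2-[(4-methoxybenzyl)oxy]-3-[(triethylsilyl)oxy]butanoate F2. Acylation of the trianion of 3 with F2 gives methyl (8R,9R)-4-methoxy-8-[(4-methoxybenzyl)oxy]-3,5,7-trioxo-9-[(triethylsilyl)oxy]decanoate F3, which has no free hydroxyl and can only take the aldol path at pH 9.5. This gives methyl 2,4-dihydroxy-3-methoxy-6-{(1S,2R)-1-[(4-methoxybenzyl)oxy]-2-[(triethylsilyl)oxy]propyl}benzoate F4. Pyridinium p-toluenesulfonate in MeOH then removes the silyl group to give 13, which lactonises to 14 as in step 6.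

Step 7. The 6-phenoxide of 14 is flanked by a methoxy group and may be too slow on the cyclic sulfate, so that base-induced elimination of 7 or alkylation at O8 competes. The fallback sets out from 5 and 14 and comes back to the route at 16. Diol 5 is sulfonylated selectively at the more acidic α-hydroxyl (4-nitrobenzenesulfonyl chloride, Et3N, CH2Cl2, 0 °C) to methyl (2S,3R)-3-hydroxy-2-{[(4-nitrophenyl)sulfonyl]oxy}butanoate F5. Silylation (Et3SiOSO2CF3, 2,6-lutidine) gives methyl (2S,3R)-2-{[(4-nitrophenyl)sulfonyl]oxy}-3-[(triethylsilyl)oxy]butanoate F6, which can no longer close to an epoxide. The cesium 6-phenoxide of 14 (Cs2CO3, DMF) displaces the sulfonate of F6 by SN2 with inversion to give methyl (2R,3R)-2-({(3R,4S)-8-hydroxy-7-methoxy-4-[(4-methoxybenzyl)oxy]-3-methyl-1-oxoisochroman-6-yl}oxy)-3-[(triethylsilyl)oxy]butanoate F7. Pyridinium p-toluenesulfonate in MeOH then frees the hydroxyl to give 16.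

**Further compounds**
F1 | step 8 | (4R,5R)-5-hydroxy-4-({(3R,4S)-8-hydroxy-7-methoxy-4-[(4-methoxybenzyl)oxy]-3-methyl-1-oxoisochroman-6-yl}oxy)-N-methoxy-N-methyl-3-oxohexanamide | C[C@@H](O)[C@@H](Oc1cc2c(c(O)c1OC)C(=O)O[C@H](C)[C@H]2OCc1ccc(OC)cc1)C(=O)CC(=O)N(C)OC
F2 | step 6 | methyl (2R,3R)-2-[(4-methoxybenzyl)oxy]-3-[(triethylsilyl)oxy]butanoate | C[C@@H](O[Si](CC)(CC)CC)[C@@H](OCc1ccc(OC)cc1)C(=O)OC
F3 | step 6 | methyl (8R,9R)-4-methoxy-8-[(4-methoxybenzyl)oxy]-3,5,7-trioxo-9-[(triethylsilyl)oxy]decanoate | C[C@@H](O[Si](CC)(CC)CC)[C@@H](OCc1ccc(OC)cc1)C(=O)CC(=O)C(OC)C(=O)CC(=O)OC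
F4 | step 6 | methyl 2,4-dihydroxy-3-methoxy-6-{(1S,2R)-1-[(4-methoxybenzyl)oxy]-2-[(triethylsilyl)oxy]propyl}benzoate | C[C@@H](O[Si](CC)(CC)CC)[C@@H](OCc1ccc(OC)cc1)c1cc(O)c(OC)c(O)c1C(=O)OC
F5 | step 7 | methyl (2S,3R)-3-hydroxy-2-{[(4-nitrophenyl)sulfonyl]oxy}butanoate | C[C@@H](O)[C@H](OS(=O)(=O)c1ccc(cc1)[N+](=O)[O-])C(=O)OC
F6 | step 7 | methyl (2S,3R)-2-{[(4-nitrophenyl)sulfonyl]oxy}-3-[(triethylsilyl)oxy]butanoate | C[C@@H](O[Si](CC)(CC)CC)[C@H](OS(=O)(=O)c1ccc(cc1)[N+](=O)[O-])C(=O)OC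
F7 | step 7 | methyl (2R,3R)-2-({(3R,4S)-8-hydroxy-7-methoxy-4-[(4-methoxybenzyl)oxy]-3-methyl-1-oxoisochroman-6-yl}oxy)-3-[(triethylsilyl)oxy]butanoate | C[C@@H](O[Si](CC)(CC)CC)[C@@H](Oc1cc2c(c(O)c1OC)C(=O)O[C@H](C)[C@H]2OCc1ccc(OC)cc1)C(=O)OC
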